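**Conventions.** The locants C1–C10 of the target are used for every intermediate, decalins included. The cycloheptene is C1 (angelate carbinol), C2, C3 (methylated alkene carbon), C4, C5 (aroyloxy carbinol), C6 (fusion CH), C7 (methylated fusion carbon); the cyclopentane is C7, C8, C9, C10 (isopropyl carbinol), C6. β is the face of the angular C7 methyl, α the opposite face. PMB = 4-methoxybenzyl, TBS = tert-butyldimethylsilyl.

## Analysis of the target

Compound 37 is a daucane-type sesquiterpenoid diester on a trans-fused bicyclo[5.3.0]decane, a cycloheptene (C1–C7) fused along C6–C7 to a cyclopentane (C7, C8, C9, C10, C6). It has five stereocentres: quaternary C7 (β-methyl), C6 (α-H), C5 (α-aroyloxy, cis to H6), C1 (α-angeloyloxy, trans to the C7 methyl) and the tertiary carbinol C10 (β-OH, α-isopropyl); the angelate adds a Z-configured trisubstituted alkene. Apart from the C10 hydroxyl, every group attached to the core besides the angular methyl (O1, O5, H6, the isopropyl group) lies on the α face. The sensitive groups are the angelate (Z to E isomerisation when the acid is activated), the allylic C1 ester, the tertiary alcohol (dehydration, and retro-aldol cleavage whenever C5 is a carbonyl), the free phenol and two different esters that must go on one after the other. The difficulty is that C1, C5 and C10 all flank the ring fusion, and reagents approach the trans-fused core anti to the angular methyl, from the α face. That suits the isopropyl nucleophile and oxygen-transfer reagents, but not hydride reduction of a C1 or C5 carbonyl, which would leave the oxygen on the β face. The strategy rests on the C5 oxygen lying next to the C6–C7 fusion bond: in a decalin in which C7 is bonded to C5 (ring A: C5, C6, C10, C9, C8, C7; ring B: C7, C1, C2, C3, C4, C5), moving C7 from C5 to C6 while the tertiary C5 oxygen becomes a carbonyl creates both rings of 37 at once.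

## Retrosynthetic reasoning

**Esters.** Target 37 comes from silyl ether 36, cut at the C5 acyl–oxygen bond into diol 34 and acid 35. Diol 34 comes from 33, cut at the C1 acyl–oxygen bond into allylic alcohol 31 and angelic acid 32. The esters go on last because both are base-labile and the angelate isomerises. The angelate is attached while C5 is still a silyl ether, so each acylation meets one free secondary hydroxyl.

**C1–O and C2=C3.** Allylic alcohol 31 is traced to epoxide 30 and that to alkene 29. Reduction of a C1 carbonyl is not used, because hydride would enter anti to the C7 methyl and leave the oxygen on the β face. Epoxidation delivers oxygen from that same α face, and a syn β-elimination of the epoxide then moves the unsaturation to C2=C3. This needs H3 on the α face, so the C3 methyl must be β.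

**C10–isopropyl.** Tertiary alcohol 29 is cut at the C10–isopropyl bond to ketone 27 and isopropylmagnesium chloride 28. Addition anti to the angular methyl sets the C10 configuration of 37.

**C1 ketone to alkene.** Ketone 27 goes back through alcohol 26 and PMB ether 25 to enol triflate 24, ketone 22 and dioxolane 21. The C1 carbonyl is removed via its only possible enol (C7 is quaternary) before the tertiary alcohol exists.

**C5–O and C6–H.** Silyl ether 21 and alcohol 20 come from alkene 18 by hydroboration. One syn addition from the α face gives the trans ring fusion and the C5 configuration together. Alkene 18 comes from ketone 14 through enol ether 15 and triflate 17. The C6 centre of 14 is erased on purpose. Equilibrating 14 with base is avoided because the C6 enolate can expel the C10 oxygen, and hydride reduction at C5 would again put the oxygen on the β face.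

**Key disconnection.** Hydroazulenone 14 is cut at C6–C7 and reconnected C5–C7, giving decalin mesylate 12. The forward 1,2-shift must move only C7, invert C6 and turn the C5 alkoxide into the ketone.

**Precursor.** Mesylate 12 comes from diol 11, alkene 10, alcohol 9, ketal 8 and enedione 7 by standard functional-group changes. The diol must be α so that the secondary mesylate is equatorial.

**Decalin.** Enedione 7 is cut at C5–C6 (aldol) to triketone 5, and 5 at C7–C8 (Michael) to dione 3 and enone 4. Dione 3 comes from 1 and 2.

## Alternatives that were turned down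

Alternative 1: Conjugate methylation with aldol trapping on a cyclopentenone. The disconnection cuts the C7–methyl bond and the C5–C6 bond and leads back to cyclopentenone A1, which is 3-[(methoxymethoxy)methyl]cyclopent-2-en-1-one, and to aldehyde A2, which is 3-methylbut-3-enal. In the forward key step Cu(OTf)2 with a chiral phosphoramidite transfers a methyl group from AlMe3 to C7 of A1, and the aluminium enolate so formed adds to A2 to give aldol A3, a trans-2,3-disubstituted cyclopentanone. In its favour, the quaternary centre is made by asymmetric catalysis, and A3 already has C5, C6 and C7 as in 37, including the trans relationship at C6/C7. On this point it is stronger than the chosen route, which has to set C6 a second time. Against it, no ring is closed. Aldehyde A2 is β,γ-unsaturated and conjugates and enolises easily under Lewis-acidic enolate conditions. Aldol A3 is a β-hydroxy cyclopentanone, prone to retro-aldol cleavage and dehydration. The seven-membered ring would still have to be closed between C1 and C2; a carbonyl-ene or Prins closure onto the 1,1-disubstituted alkene of A3 would leave an exocyclic or C3=C4 alkene instead of C2=C3 and an uncontrolled C1 carbinol. In comparison, the chosen strategy closes both rings in one stereospecific step from a decalin made by textbook reactions, at the price of the later correction at C6.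

Alternative 2: Enone photocycloaddition followed by glycol cleavage. The disconnection cuts C1–C7 and C5–C6 as a [2+2] cycloaddition between enone A4, which is 3-methylcyclopent-2-en-1-one, and bis(silyl enol ether) A5, which is 4-methyl-1,2-bis(trimethylsilyloxy)cyclopent-1-ene; the C1–C5 bond of the cyclobutane is cleaved afterwards. In the forward key step A4 and A5 are irradiated in the presence of a chiral oxazaborolidine activated by AlBr3 to give cyclobutane A6. In its favour, it is the shortest way to the whole bicyclic carbon skeleton with both methyl groups, and in step count to the ring system it is stronger than the chosen route. Against it, an enantioselective Lewis-acid-mediated intermolecular [2+2] with a tetrasubstituted, acid-labile partner such as A5 is not secured, and the uncatalysed background reaction of A4 competes. After glycol cleavage of A6, C1, C5 and C10 are all ketones. C5 and C10 flank C6 as an enolised 1,3-diketone, so C6 is lost and isopropyl addition at C10 cannot be separated from chemistry at C5. C1 and C5 would have to be reduced by hydride, which attacks the trans-fused core anti to the angular methyl and gives the β-carbinols. In comparison, the chosen strategy delivers C1 (ketal), C5 (ketone) and C10 (ether) in three different states and builds C1–O and C5–O by oxygen transfer.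

Alternative 3: Allenylsilane annulation. The disconnection cuts C7–C8 and C6–C10 and leads to cycloheptenone A7, which is 4-(tert-butyldimethylsilyloxy)-3-methylcyclohept-2-en-1-one, and to allenylsilane A8, which is trimethyl(4-methylpenta-1,2-dien-3-yl)silane. In the forward key step TiCl4 activates A7, the CH2 terminus of A8 attacks C7, a 1,2-silyl shift follows and the titanium enolate closes onto the isopropyl-bearing carbon to give silylcyclopentene A9. In its favour, it is convergent and installs the isopropyl carbon, the cyclopentane and the quaternary centre in one step. In convergence it is stronger than the linear chosen route. Against it, A7 is a β,β-disubstituted enone with a γ-silyloxy group and therefore a poor acceptor, and its allylic silyl ether can ionise under TiCl4. Product A9 is cis-fused, so C6 needs the same correction. In A9, C10 is an alkene carbon, so the tertiary β-alcohol would need protodesilylation and hydration of a tetrasubstituted alkene on the face syn to the angular methyl. The steering silyloxy group of A9 ends up cis to the methyl, opposite to C1 of 37. The C3 methyl and the C2=C3 alkene are missing, and enantiopure A7 needs its own synthesis, as does A8. In comparison, the chosen route carries the C10 oxygen as a ketone precursor, so addition anti to the methyl gives the right carbinol, and it has the C3 methyl from the first step.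

Key step: step 9

**Assumptions.**
- Step 2 is taken to give the cis-dimethyl triketone 5 as the isolated product; if the alkylation is not face-selective, the trans isomer is removed there by chromatography. Only the cis series keeps the C3 methyl equatorial in the decalin (needed for steps 7 and 9) and puts H3 on the α face (needed for step 22).
- 4-(tert-Butyldimethylsilyloxy)benzoic acid 35 is taken as a catalogue compound.
- The C10 oxygen is carried as a PMB ether rather than a silyl ether: it is a poorer β-leaving group, cannot migrate to O5 and is orthogonal to the C5 silyl ether.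

## Route

Step 1
Reactants: 1 5-methylcyclohexane-1,3-dione; 2 iodomethane
Product: 3 2,5-dimethylcyclohexane-1,3-dione
Conditions: KOH, H2O/MeOH, 65 °C
Reagents that add atoms: none
Why: C-alkylation of the doubly stabilised dione enolate; the protic medium favours carbon over oxygen attack, and no stereocentre is fixed because C2 remains enolisable.

Step 2
Reactants: 3 2,5-dimethylcyclohexane-1,3-dione; 4 methyl vinyl ketone
Product: 5 cis-2,5-dimethyl-2-(3-oxobutyl)cyclohexane-1,3-dione
Conditions: H2O, AcOH (cat.), hydroquinone (cat.), 75 °C
Reagents that add atoms: none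
Why: Michael addition under near-neutral aqueous conditions builds the quaternary carbon (future C7); 5 has a mirror plane, so its two ring carbonyls are enantiotopic, and the cis methyl relationship fixes the later C3/C7 relationship (see assumptions).

Step 3
Reactants: 5 cis-2,5-dimethyl-2-(3-oxobutyl)cyclohexane-1,3-dione
Product: 7 (4aS,7S)-4a,7-dimethyl-4,4a,7,8-tetrahydronaphthalene-2,5(3H,6H)-dione, via cis-fused aldol ketol 6 (not isolated)
Conditions: L-proline (cat.), DMSO, rt
Reagents that add atoms: none
Why: Proline-mediated intramolecular aldol condensation (Hajos–Parrish–Eder–Sauer–Wiechert reaction): the side-chain enamine adds to one of the two enantiotopic ring carbonyls under direction by the proline carboxylic acid, which sets C7, and the ketol dehydrates to the enone. Recrystallisation of 7 is planned to raise the enantiomeric purity.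

Step 4
Reactants: 7 (4aS,7S)-4a,7-dimethyl-4,4a,7,8-tetrahydronaphthalene-2,5(3H,6H)-dione
Product: 8 C1 ethylene ketal of 7 (spiro-dioxolane at C1; C10 enone intact)
Conditions: ethylene glycol, TsOH·H2O (cat.), 4 Å molecular sieves, rt
Reagents that add atoms: ethylene glycol OCCO
Why: Acid-catalysed ketalisation selects the saturated C1 ketone over the less electrophilic conjugated C10 ketone; at room temperature the enone double bond stays at C5=C6.

Step 5
Reactants: 8 C1 ethylene ketal of 7
Product: 9 10β-allylic alcohol (C5=C6; C1 dioxolane)
Conditions: NaBH4, CeCl3·7H2O, MeOH, −78 to 0 °C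
Reagents that add atoms: none
Why: Luche 1,2-reduction; axial hydride delivery to the half-chair enone should give the pseudo-equatorial 10β-alcohol, cis to the angular methyl.

Step 6
Reactants: 9 10β-allylic alcohol
Product: 10 10β-(4-methoxybenzyl) ether of 9
Conditions: NaH, 4-methoxybenzyl chloride, Bu4NI (cat.), THF/DMF, 0 °C to rt
Reagents that add atoms: 4-methoxybenzyl chloride COc1ccc(CCl)cc1
Why: Williamson etherification; the ether is inert to the base of step 9 and is removed oxidatively in step 18.

Step 7
Reactants: 10 10β-(4-methoxybenzyl) ether of 9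
Product: 11 trans-decalin 5α,6α-diol (tertiary axial 5α-OH; equatorial 6α-OH; 10β-OPMB; C1 dioxolane)
Conditions: OsO4 (cat.), N-methylmorpholine N-oxide, acetone/H2O, rt
Reagents that add atoms: osmium tetroxide O=[Os](=O)(=O)=O; N-methylmorpholine N-oxide C[N+]1([O-])CCOCC1
Why: Syn-dihydroxylation of the trisubstituted alkene from the α face, anti to the axial C7 methyl and anti to the allylic ether (the two effects reinforce). The equatorial C3 methyl anchors ring B in the chair that keeps the C7 methyl axial.

Step 8
Reactants: 11 trans-decalin 5α,6α-diol
Product: 12 6α-methanesulfonate of 11 (free tertiary 5α-OH)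
Conditions: MsCl, Et3N, CH2Cl2, −10 °C
Reagents that add atoms: methanesulfonyl chloride CS(=O)(=O)Cl
Why: Sulfonylation of the only secondary hydroxyl; the tertiary C5 hydroxyl does not react under these conditions.

Step 9
Reactants: 12 6α-methanesulfonate of 11
Product: 14 cis-fused hydroazulen-5-one (6β-H; C1 dioxolane; 10β-OPMB; 3β,7β-dimethyl), via potassium C5 alkoxide 13 (not isolated)
Conditions: KOtBu (1.05 equiv), THF, 0 °C, then NH4Cl (aq.)
Reagents that add atoms: none
Why: KOtBu deprotonates the tertiary C5 hydroxyl; in the rigid trans-decalin the equatorial C6–OMs bond is anti-periplanar to the C5–C7 ring bond, so the alkoxide pushes, C7 migrates from C5 to C6 and mesylate leaves in one pinacol-type 1,2-shift that forms C6–C7 and the C5 carbonyl. The closest known reaction type is the base-induced rearrangement of trans-decalin-1,2-diol monosulfonates to hydroazulenones. Ring A (C5, C6, C10, C9, C8, C7) contracts to the cyclopentane by loss of C5, and ring B (C7, C1–C5) expands to the cycloheptanone by insertion of C6; both changes are the same bond migration. C7 migrates with retention and C6 is inverted by backside displacement, so the new C6 centre (H6 β, cis fusion) is dictated by the α-mesylate set in step 7. The step needs migration of C7 only: C4 is gauche to the leaving group, the C10–C9 bond is anti-periplanar but not attached to the alkoxide carbon, and epoxide closure is impossible because the axial O5 and the equatorial mesylate are gauche. One equivalent of base at 0 °C and a prompt quench should keep the product from enolising toward C6, which would expel the C10 ether.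

Step 10
Reactants: 14 cis-fused hydroazulen-5-one
Product: 15 C5 trimethylsilyl enol ether with C5=C6 double bond
Conditions: Me3SiCl, Et3N, DMF, 80 °C
Reagents that add atoms: chlorotrimethylsilane C[Si](C)(C)Cl
Why: Enol silylation with amine base under equilibrating conditions should favour the more substituted enol ether (C5=C6, exocyclic to the five-membered ring) without a free enolate, so the β-ether at C10 is not expelled. The C6 centre is erased on purpose; any C4=C5 isomer is carried on and removed after step 13.

Step 11
Reactants: 15 C5 trimethylsilyl enol ether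
Product: 17 C5 enol triflate with C5=C6 double bond, via lithium C5 enolate 16 (not isolated)
Conditions: MeLi, THF, 0 °C; then N-(5-chloro-2-pyridyl)triflimide, −78 °C
Reagents that add atoms: N-(5-chloro-2-pyridyl)bis(trifluoromethanesulfonimide) FC(F)(F)S(=O)(=O)N(c1ccc(Cl)cn1)S(=O)(=O)C(F)(F)F
Why: MeLi cleaves the Si–O bond to the regiodefined lithium enolate, which the reactive pyridyl triflimide sulfonylates on oxygen at low temperature before the enolate can eliminate the C10 ether.

Step 12
Reactants: 17 C5 enol triflate
Product: 18 alkene with C5=C6 double bond (C1 dioxolane; 10β-OPMB)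
Conditions: Pd(OAc)2 (cat.), PPh3, Bu3N, HCO2H, DMF, 60 °C
Reagents that add atoms: none
Why: Palladium-catalysed formate reduction of an enol triflate: zerovalent palladium formed in situ inserts into the C–O bond, formate replaces triflate and loses CO2, and the vinylpalladium hydride eliminates the alkene reductively.

Step 13
Reactants: 18 alkene with C5=C6 double bond
Product: 20 trans-fused 5α-alcohol (6α-H; C1 dioxolane; 10β-OPMB), via 5α-alkylborane 19 (not isolated)
Conditions: BH3·THF, THF, 0 °C to rt; then NaOH, H2O2, 0 °C
Reagents that add atoms: borane–tetrahydrofuran complex B.C1CCOC1; hydrogen peroxide OO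
Why: Hydroboration–oxidation: boron adds to the less substituted C5 and hydrogen to C6 in one syn addition from the α face, anti to the two allylic β substituents (C7 methyl and C10 ether), and oxidation with retention gives 5α-OH and 6α-H. The trans ring fusion and the C5 configuration are thus set together by the mechanism, not by equilibration or hydride reduction.

Step 14
Reactants: 20 trans-fused 5α-alcohol
Product: 21 5α-TBS ether of 20
Conditions: tBuMe2SiOTf, 2,6-lutidine, CH2Cl2, −78 to 0 °C
Reagents that add atoms: tert-butyldimethylsilyl trifluoromethanesulfonate CC(C)(C)[Si](C)(C)OS(=O)(=O)C(F)(F)F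
Why: Silyl triflate silylation of the hindered secondary alcohol in the presence of a hindered, non-nucleophilic base.

Step 15
Reactants: 21 5α-TBS ether of 20
Product: 22 C1 ketone (5α-OTBS; 10β-OPMB; trans-fused)
Conditions: TsOH·H2O (cat.), acetone/H2O, rt
Reagents that add atoms: water O
Why: Acid-catalysed hydrolysis (transketalisation to acetone) of the dioxolane; the hindered secondary silyl ether and the PMB ether should tolerate these mild conditions.

Step 16
Reactants: 22 C1 ketone
Product: 24 C1 enol triflate with C1=C2 double bond, via potassium C1 enolate 23 (not isolated)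
Conditions: KN(SiMe3)2, THF, −78 °C; then PhNTf2, −78 to 0 °C
Reagents that add atoms: N-phenylbis(trifluoromethanesulfonimide) FC(F)(F)S(=O)(=O)N(c1ccccc1)S(=O)(=O)C(F)(F)F
Why: The C1 ketone has α-hydrogens only at C2 because C7 is quaternary, so deprotonation and O-sulfonylation can give only one enol triflate.

Step 17
Reactants: 24 C1 enol triflate
Product: 25 alkene with C1=C2 double bond (5α-OTBS; 10β-OPMB)
Conditions: Pd(OAc)2 (cat.), PPh3, Bu3N, HCO2H, DMF, 60 °C
Reagents that add atoms: none
Why: Same palladium-catalysed formate reduction as in step 12; it leaves the cis-disubstituted C1=C2 alkene.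

Step 18
Reactants: 25 alkene with C1=C2 double bond
Product: 26 10β-alcohol (C1=C2; 5α-OTBS)
Conditions: DDQ, CH2Cl2/pH 7 buffer, 0 °C to rt
Reagents that add atoms: none
Why: Oxidative cleavage of the 4-methoxybenzyl ether by benzylic hydride abstraction and hydrolysis; the silyl ether and the isolated alkene are inert.

Step 19
Reactants: 26 10β-alcohol
Product: 27 C10 ketone (C1=C2; 5α-OTBS; 6α-H)
Conditions: Dess–Martin periodinane, NaHCO3, CH2Cl2, rt
Reagents that add atoms: none
Why: Dess–Martin oxidation under buffered conditions, so that C6 (now α to the ketone) is not epimerised and the β-silyloxy group is not eliminated.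

Step 20
Reactants: 27 C10 ketone; 28 isopropylmagnesium chloride
Product: 29 10β-hydroxy-10α-isopropyl compound (C1=C2; 5α-OTBS)
Conditions: CeCl3, THF, −78 °C
Reagents that add atoms: none
Why: Organocerium addition (isopropylcerium dichloride formed in the flask), which suppresses enolisation and β-hydride reduction of the hindered cyclopentanone. Attack from the α face, anti to the C7 methyl that stands 1,3 to C10 on the five-membered ring and past the small H6, should give the 10α-isopropyl-10β-ol.

Step 21
Reactants: 29 10β-hydroxy-10α-isopropyl compound
Product: 30 1α,2α-epoxide of 29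
Conditions: mCPBA, NaHCO3, CH2Cl2, 0 °C
Reagents that add atoms: 3-chloroperoxybenzoic acid OOC(=O)c1cccc(Cl)c1
Why: Prilezhaev epoxidation of the only alkene, anti to the C7 methyl next to C1 and anti to the allylic C3 methyl. Oxygen is placed at C1 on the face from which a hydride would have attacked a C1 carbonyl.

Step 22
Reactants: 30 1α,2α-epoxide of 29
Product: 31 1α-allylic alcohol (C2=C3; 5α-OTBS; 10β-OH; 10α-isopropyl)
Conditions: Et2AlCl, lithium 2,2,6,6-tetramethylpiperidide (excess), toluene, 0 °C to rt
Reagents that add atoms: none
Why: Isomerisation of an epoxide to an allylic alcohol with a hindered aluminium amide: aluminium binds the epoxide oxygen and the amide removes the syn β-hydrogen through a cyclic transition state. The only β-hydrogen is H3 (C7 is quaternary) and it is α, syn to the oxygen, so C2–O breaks, C2=C3 forms and C1 keeps its α-oxygen.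

Step 23
Reactants: 31 1α-allylic alcohol; 32 angelic acid
Product: 33 1α-angelate of 31
Conditions: 2,4,6-trichlorobenzoyl chloride, Et3N, toluene, rt; then 31, 80 °C
Reagents that add atoms: none
Why: Yamaguchi-type esterification through the mixed anhydride without a nucleophilic catalyst, chosen to keep the Z geometry of the angeloyl group; only the secondary allylic hydroxyl reacts, the tertiary one does not.

Step 24
Reactants: 33 1α-angelate of 31
Product: 34 1α-angeloyloxy-5α,10β-diol
Conditions: HF·pyridine, pyridine, THF, 0 °C to rt
Reagents that add atoms: none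
Why: Fluoride desilylation under mildly acidic conditions that leave the allylic angelate and the tertiary alcohol untouched.

Step 25
Reactants: 34 1α-angeloyloxy-5α,10β-diol; 35 4-(tert-butyldimethylsilyloxy)benzoic acid
Product: 36 aryl TBS ether of the target
Conditions: EDC·HCl, DMAP, CH2Cl2, rt
Reagents that add atoms: none
Why: Steglich esterification of the secondary C5 hydroxyl; the tertiary C10 hydroxyl is not acylated.

Step 26
Reactants: 36 aryl TBS ether of the target
Product: 37 target CNP0273650.2
Conditions: Bu4NF, AcOH, THF, 0 °C
Reagents that add atoms: none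
Why: Buffered fluoride cleaves the aryl silyl ether much faster than it touches the esters; acetic acid prevents phenoxide-mediated acyl transfer.

## Compound list

1 | 5-methylcyclohexane-1,3-dione | CC1CC(=O)CC(=O)C1 | starting material
2 | iodomethane | CI | starting material
3 | 2,5-dimethylcyclohexane-1,3-dione | CC1CC(=O)C(C)C(=O)C1 | intermediate
4 | methyl vinyl ketone | CC(=O)C=C | starting material
5 | cis-2,5-dimethyl-2-(3-oxobutyl)cyclohexane-1,3-dione (methyl groups cis; achiral) | CC(=O)CC[C@]1(C)C(=O)C[C@@H](C)CC1=O | intermediate
6 | cis-fused aldol ketol (tertiary C5 hydroxyl cis to the C7 methyl; C1 and C10 ketones) | O=C1CC[C@]2(C)C(=O)C[C@@H](C)C[C@]2(O)C1 | intermediate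
7 | (4aS,7S)-4a,7-dimethyl-4,4a,7,8-tetrahydronaphthalene-2,5(3H,6H)-dione (C1 and C10 ketones, C5=C6, 3β,7β-dimethyl) | O=C1CC[C@]2(C)C(=O)C[C@@H](C)CC2=C1 | intermediate
8 | C1 ethylene ketal of 7 | O=C1CC[C@]2(C)C3(OCCO3)C[C@@H](C)CC2=C1 | intermediate
9 | 10β-allylic alcohol (C5=C6, C1 dioxolane) | O[C@H]1CC[C@]2(C)C3(OCCO3)C[C@@H](C)CC2=C1 | intermediate
10 | 10β-(4-methoxybenzyl) ether of 9 | COc1ccc(CO[C@H]2CC[C@]3(C)C4(OCCO4)C[C@@H](C)CC3=C2)cc1 | intermediate
11 | trans-decalin 5α,6α-diol (10β-OPMB, C1 dioxolane, 3β,7β-dimethyl) | O[C@@H]1[C@@H](OCc2ccc(OC)cc2)CC[C@]3(C)C4(OCCO4)C[C@@H](C)C[C@@]13O | intermediate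
12 | 6α-methanesulfonate of 11 (key-step precursor) | CS(=O)(=O)O[C@@H]1[C@@H](OCc2ccc(OC)cc2)CC[C@]3(C)C4(OCCO4)C[C@@H](C)C[C@@]13O | intermediate
13 | potassium C5 alkoxide of 12 | CS(=O)(=O)O[C@@H]1[C@@H](OCc2ccc(OC)cc2)CC[C@]3(C)C4(OCCO4)C[C@@H](C)C[C@@]13[O-].[K+] | intermediate
14 | cis-fused hydroazulen-5-one (6β-H, C1 dioxolane, 10β-OPMB, 3β,7β-dimethyl) | O1CCOC12C[C@@H](C)CC(=O)[C@H]3[C@]2(C)CC[C@@H]3OCc4ccc(OC)cc4 | intermediate
15 | C5 trimethylsilyl enol ether (C5=C6) | O1CCOC12C[C@@H](C)CC(O[Si](C)(C)C)=C3[C@]2(C)CC[C@@H]3OCc4ccc(OC)cc4 | intermediate
16 | lithium C5 enolate (C5=C6) | O1CCOC12C[C@@H](C)CC([O-])=C3[C@]2(C)CC[C@@H]3OCc4ccc(OC)cc4.[Li+] | intermediate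
17 | C5 enol triflate (C5=C6) | O1CCOC12C[C@@H](C)CC(OS(=O)(=O)C(F)(F)F)=C3[C@]2(C)CC[C@@H]3OCc4ccc(OC)cc4 | intermediate
18 | alkene with C5=C6 (C1 dioxolane, 10β-OPMB) | O1CCOC12C[C@@H](C)CC=C3[C@]2(C)CC[C@@H]3OCc4ccc(OC)cc4 | intermediate
19 | 5α-alkylborane (6α-H) | O1CCOC12C[C@@H](C)C[C@H](B)[C@@H]3[C@]2(C)CC[C@@H]3OCc4ccc(OC)cc4 | intermediate
20 | trans-fused 5α-alcohol (6α-H, C1 dioxolane, 10β-OPMB) | O1CCOC12C[C@@H](C)C[C@H](O)[C@@H]3[C@]2(C)CC[C@@H]3OCc4ccc(OC)cc4 | intermediate
21 | 5α-TBS ether of 20 | O1CCOC12C[C@@H](C)C[C@H](O[Si](C)(C)C(C)(C)C)[C@@H]3[C@]2(C)CC[C@@H]3OCc4ccc(OC)cc4 | intermediate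
22 | C1 ketone (5α-OTBS, 10β-OPMB) | O=C1C[C@@H](C)C[C@H](O[Si](C)(C)C(C)(C)C)[C@@H]2[C@]1(C)CC[C@@H]2OCc3ccc(OC)cc3 | intermediate
23 | potassium C1 enolate (C1=C2) | [K+].[O-]C1=C[C@@H](C)C[C@H](O[Si](C)(C)C(C)(C)C)[C@@H]2[C@]1(C)CC[C@@H]2OCc3ccc(OC)cc3 | intermediate
24 | C1 enol triflate (C1=C2) | FC(F)(F)S(=O)(=O)OC1=C[C@@H](C)C[C@H](O[Si](C)(C)C(C)(C)C)[C@@H]2[C@]1(C)CC[C@@H]2OCc3ccc(OC)cc3 | intermediate
25 | alkene with C1=C2 (5α-OTBS, 10β-OPMB) | C1=C[C@@H](C)C[C@H](O[Si](C)(C)C(C)(C)C)[C@@H]2[C@]1(C)CC[C@@H]2OCc3ccc(OC)cc3 | intermediate
26 | 10β-alcohol (C1=C2, 5α-OTBS) | C1=C[C@@H](C)C[C@H](O[Si](C)(C)C(C)(C)C)[C@@H]2[C@]1(C)CC[C@@H]2O | intermediate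
27 | C10 ketone (C1=C2, 5α-OTBS, 6α-H) | C1=C[C@@H](C)C[C@H](O[Si](C)(C)C(C)(C)C)[C@@H]2[C@]1(C)CCC2=O | intermediate
28 | isopropylmagnesium chloride | CC(C)[Mg]Cl | starting material
29 | 10β-hydroxy-10α-isopropyl compound (C1=C2, 5α-OTBS) | C1=C[C@@H](C)C[C@H](O[Si](C)(C)C(C)(C)C)[C@@H]2[C@]1(C)CC[C@@]2(O)C(C)C | intermediate
30 | 1α,2α-epoxide of 29 | [C@@H]12O[C@@H]1[C@@H](C)C[C@H](O[Si](C)(C)C(C)(C)C)[C@@H]3[C@]2(C)CC[C@@]3(O)C(C)C | intermediate
31 | 1α-allylic alcohol (C2=C3, 5α-OTBS, 10β-OH, 10α-isopropyl) | O[C@@H]1C=C(C)C[C@H](O[Si](C)(C)C(C)(C)C)[C@@H]2[C@]1(C)CC[C@@]2(O)C(C)C | intermediate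
32 | angelic acid, (Z)-2-methylbut-2-enoic acid | C/C=C(/C)C(=O)O | starting material
33 | 1α-angelate of 31 | C/C=C(/C)C(=O)O[C@@H]1C=C(C)C[C@H](O[Si](C)(C)C(C)(C)C)[C@@H]2[C@]1(C)CC[C@@]2(O)C(C)C | intermediate
34 | 1α-angeloyloxy-5α,10β-diol | C/C=C(/C)C(=O)O[C@@H]1C=C(C)C[C@H](O)[C@@H]2[C@]1(C)CC[C@@]2(O)C(C)C | intermediate
35 | 4-(tert-butyldimethylsilyloxy)benzoic acid | CC(C)(C)[Si](C)(C)Oc1ccc(cc1)C(=O)O | starting material
36 | aryl TBS ether of the target | C/C=C(/C)C(=O)O[C@@H]1C=C(C)C[C@H](OC(=O)c3ccc(O[Si](C)(C)C(C)(C)C)cc3)[C@@H]2[C@]1(C)CC[C@@]2(O)C(C)C | intermediate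
37 | target: 1α-angeloyloxy-5α-(4-hydroxybenzoyloxy)-10β-hydroxy-10α-isopropyl-3,7β-dimethyl-6α-H-hydroazul-2-ene | C/C=C(/C)C(=O)O[C@@H]1C=C(C)C[C@H](OC(=O)c2ccc(O)cc2)[C@@H]2[C@]1(C)CC[C@@]2(O)C(C)C | target

## Step count and least certain steps

Total step count: 26. Longest linear sequence: 26 steps (1 to 37).

**Step 9 (key step).** The shift itself is stereoelectronically secured. The likely failure is what happens afterwards in the basic medium: the new ketone enolises toward C6 and expels the C10 ether, or C6 and C4 are scrambled. Fallback: from 12, the rearrangement is triggered by a Lewis acid instead of an alkoxide base. AlEt3 in CH2Cl2 at −78 °C forms the C5 aluminium alkoxide with loss of ethane and activates the sulfonate, so the same anti-periplanar C5–C7 bond migrates in a non-basic medium (organoaluminium-promoted pinacol-type rearrangement of a β-mesyloxy alcohol). It comes back at 14; no new compound is made on the way, which is recorded below as entry F0.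

**Step 10.** Enol silylation may occur toward the more accessible C4 methylene, because H6 is flanked by the C7 methyl and the C10 ether; the wrong alkene would then enter step 13. Fallback: from 14, avoid enolisation. NaBH4 should attack the cis-fused ketone from its convex β face to give the cis-fused 5α-alcohol F1. Mesylation gives the 5α-mesylate F2. Heating with DBU in toluene then eliminates through the C6 hydrogen, which is β and anti to the α-mesylate, toward the trisubstituted alkene. It comes back at 18.

**Step 13.** Facial selectivity may be poor: the seven-membered ring is flexible, and the α-oriented oxygen of the C1 dioxolane could offset the shielding of the β face, so that borane adds from the β face and the 5β,6β isomer results. Fallback: from 15, set C6 and C5 separately. MeLi, then protonation of the lithium enolate with 2,6-di-tert-butyl-4-methylphenol at −78 °C, should give the trans-fused hydroazulen-5-one F3; protonation from the wrong face only returns 14, which is recycled. Electron-transfer reduction of F3 with SmI2 (divalent samarium), H2O and Et3N in THF should then give the more stable 5α-alcohol, since a 5β-hydroxyl would be syn-axial to the C7 methyl. It comes back at 20.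

**Step 22.** Abstraction of the tertiary H3 by the bulky amide may be slow, so that metalation of the epoxide C–H (ketone formation) or ethyl transfer from aluminium competes. Fallback: from 29, skip the epoxide. A Schenck ene reaction with singlet oxygen (O2, light, tetraphenylporphyrin, CH2Cl2; expected to be slow on a disubstituted alkene) should add oxygen at C1 from the α face and abstract the α-H3, the only allylic hydrogen, giving the 1α-allylic hydroperoxide F4. PPh3 reduces F4 to the alcohol. It comes back at 31.

**Step 23.** The activated angeloyl group may isomerise to the tigloyl group, and the alcohol next to the quaternary carbon may acylate slowly. Fallback: from 31, build the Z alkene on the substrate. Esterification with 2-[bis(2,2,2-trifluoroethoxy)phosphoryl]propanoic acid (DCC, DMAP) gives the phosphonopropanoate F5. Still–Gennari olefination of F5 with acetaldehyde (KN(SiMe3)2, 18-crown-6, THF, −78 °C) should give the Z-configured 2-methylbut-2-enoate. It comes back at 33.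

## Further compounds

F0 | step 9 | none | none
F1 | step 10 | cis-fused 5α-alcohol (6β-H, C1 dioxolane, 10β-OPMB) | O1CCOC12C[C@@H](C)C[C@H](O)[C@H]3[C@]2(C)CC[C@@H]3OCc4ccc(OC)cc4
F2 | step 10 | 5α-mesylate of F1 | O1CCOC12C[C@@H](C)C[C@H](OS(C)(=O)=O)[C@H]3[C@]2(C)CC[C@@H]3OCc4ccc(OC)cc4
F3 | step 13 | trans-fused hydroazulen-5-one (6α-H), C6 epimer of 14 | O1CCOC12C[C@@H](C)CC(=O)[C@@H]3[C@]2(C)CC[C@@H]3OCc4ccc(OC)cc4
F4 | step 22 | 1α-allylic hydroperoxide (C2=C3, 5α-OTBS, 10β-OH, 10α-isopropyl) | OO[C@@H]1C=C(C)C[C@H](O[Si](C)(C)C(C)(C)C)[C@@H]2[C@]1(C)CC[C@@]2(O)C(C)C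
F5 | step 23 | 1α-[2-(bis(2,2,2-trifluoroethoxy)phosphoryl)propanoate] of 31 | CC(C(=O)O[C@@H]1C=C(C)C[C@H](O[Si](C)(C)C(C)(C)C)[C@@H]2[C@]1(C)CC[C@@]2(O)C(C)C)P(=O)(OCC(F)(F)F)OCC(F)(F)F
A1 | alternative 1 | 3-[(methoxymethoxy)methyl]cyclopent-2-en-1-one | O=C1CCC(COCOC)=C1
A2 | alternative 1 | 3-methylbut-3-enal | O=CCC(C)=C
A3 | alternative 1 | trans-2,3-disubstituted cyclopentanone with quaternary C7 and anti aldol at C5–C6 | O=C1CC[C@](C)(COCOC)[C@H]1[C@@H](O)CC(C)=C
A4 | alternative 2 | 3-methylcyclopent-2-en-1-one | CC1=CC(=O)CC1
A5 | alternative 2 | 4-methyl-1,2-bis(trimethylsilyloxy)cyclopent-1-ene | CC1CC(O[Si](C)(C)C)=C(O[Si](C)(C)C)C1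
A6 | alternative 2 | cis-anti-cis tricyclic cyclobutane bis(silyl ether) with C10 ketone | O=C1CC[C@@]2(C)[C@@H]1[C@]3(O[Si](C)(C)C)C[C@@H](C)C[C@]23O[Si](C)(C)C
A7 | alternative 3 | 4-(tert-butyldimethylsilyloxy)-3-methylcyclohept-2-en-1-one | CC(C)(C)[Si](C)(C)O[C@H]1CCCC(=O)C=C1C
A8 | alternative 3 | trimethyl(4-methylpenta-1,2-dien-3-yl)silane | C=C=C(C(C)C)[Si](C)(C)C
A9 | alternative 3 | cis-fused trimethylsilylcyclopentene-annulated cycloheptanone | CC(C)(C)[Si](C)(C)O[C@H]1CCCC(=O)[C@H]2[C@]1(C)CC([Si](C)(C)C)=C2C(C)C
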